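**Plan**
1. Retrosynthetic cuts: (a) the tertiary ester C–O and the C3–isopropyl bond, back to a C3 ketone; (b) the C6 methyl and C5=C6, back to a saturated C7 ketone; (c) C4–O and C3a–H, back to a C3a=C4 alkene; (d) the C8–C8a bond; (e) the C4–C3a bond (alkenyllithium plus Weinreb amide).
2. Feature used in (d): after (c) the seven-membered ring holds the γ,δ-unsaturated ketone C7(=O)–C8–C8a–C3a=C4 with C8a quaternary, the retron of a Claisen shift. Reconnecting O to C4 gives a 2-methylideneoxolane, the cycloisomer of an acyclic 1-cyclopentenylpent-4-yn-1-ol.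
3. Forward: the five-membered carbocycle is bought; the alkynol closes a temporary oxolane, which ring-enlarges by a [3,3] shift to the cyclohept-4-enone (a skeletal rearrangement that forms C8–C8a). Then follow hydroboration, the C3 ketone, isopropyl addition with acylation in the same flask, the C7 enone and global desilylation.
4. Stereochemistry: the C4 carbinol (CBS reduction) passes its chirality to quaternary C8a in the rearrangement. The angular methyl then steers the hydroboration (C3a, C4) and, with the C3a substituent, the isopropyl addition (C3). A second CBS reduction sets a temporary C3 carbinol (PMB ether) that shields one face and is later oxidised.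
5. Helpers: TMS on the alkyne, ethylene ketal on C7, TBS on O4 and on the phenol; all are removed on the way.

Key step: step 6

Remark: hydroazulene numbering is used for all bicyclic compounds (five-membered ring C1, C2, C3, C3a, C8a; seven-membered ring C3a, C4, C5, C6, C7, C8, C8a); 1, 4, 19 and all reagents are taken as commercial.

**Step 1**
Reactants: 1 2-bromo-3-methylcyclopent-2-en-1-one
Product: 2 (S)-2-bromo-3-methylcyclopent-2-en-1-ol
Conditions: (R)-2-methyl-CBS-oxazaborolidine (10 mol %), BH3·SMe2, THF, −20 °C; MeOH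
Reagents that add atoms: none
Why: CBS reduction in which the bromo-substituted alkenyl carbon acts as the large group, so the (R)-catalyst should give the (S)-alcohol, a temporary stereocentre that later keeps the ether oxygen on the face away from the incoming reagents.

**Step 2**
Reactants: 2 (S)-2-bromo-3-methylcyclopent-2-en-1-ol
Product: 3 (S)-2-bromo-3-methylcyclopent-2-en-1-yl 4-methoxybenzyl ether
Conditions: NaH, 4-methoxybenzyl chloride, n-Bu4NI (cat.), THF/DMF, 0 °C to rt
Reagents that add atoms: 4-methoxybenzyl chloride, COc1ccc(CCl)cc1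
Why: Williamson ether synthesis on the sodium alkoxide leaves the stereocentre untouched and gives an ether that tolerates organolithiums, borane and hot base but leaves later with DDQ.

**Step 3**
Reactants: 4 5-(trimethylsilyl)pent-4-ynoic acid
Product: 5 N-methoxy-N-methyl-5-(trimethylsilyl)pent-4-ynamide
Conditions: 1,1'-carbonyldiimidazole, CH2Cl2, rt; then MeNH(OMe)·HCl
Reagents that add atoms: N,O-dimethylhydroxylamine hydrochloride, CNOC.Cl
Why: Weinreb amide formation through the acyl imidazole, the silyl cap removing the acidic alkyne proton that would otherwise quench the alkenyllithium of step 4.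

**Step 4**
Reactants: 3 (S)-2-bromo-3-methylcyclopent-2-en-1-yl 4-methoxybenzyl ether; 5 N-methoxy-N-methyl-5-(trimethylsilyl)pent-4-ynamide
Product: 8 1-[(5S)-5-(4-methoxybenzyloxy)-2-methylcyclopent-1-en-1-yl]-5-(trimethylsilyl)pent-4-yn-1-one, via vinyllithium 6 (not isolated), via lithium hemiaminal 7 (not isolated)
Conditions: t-BuLi (2 equiv), Et2O, −78 °C; then 5, −78 to 0 °C; aq. HCl (0.5 M), 0 °C
Reagents that add atoms: none
Why: Bromine–lithium exchange (the second equivalent of t-BuLi destroys the t-BuBr formed) followed by Weinreb ketone synthesis, in which the chelated tetrahedral adduct 7 prevents over-addition and collapses to the ketone only on work-up.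

**Step 5**
Reactants: 8 1-[(5S)-5-(4-methoxybenzyloxy)-2-methylcyclopent-1-en-1-yl]-5-(trimethylsilyl)pent-4-yn-1-one
Product: 10 (1S)-1-[(5S)-5-(4-methoxybenzyloxy)-2-methylcyclopent-1-en-1-yl]pent-4-yn-1-ol, via silylalkynol 9 (not isolated)
Conditions: (R)-2-methyl-CBS-oxazaborolidine (20 mol %), BH3·SMe2, THF, −30 °C; MeOH; then K2CO3, MeOH, rt
Reagents that add atoms: none
Why: CBS reduction with the tetrasubstituted cycloalkenyl group as the large substituent, so the (R)-catalyst should give the (S)-carbinol under reagent control, followed by methanolysis of the alkynyl C–Si bond in the same flask.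

**Step 6**
Reactants: 10 (1S)-1-[(5S)-5-(4-methoxybenzyloxy)-2-methylcyclopent-1-en-1-yl]pent-4-yn-1-ol
Product: 12 (3S,8aR)-3-(4-methoxybenzyloxy)-8a-methyl-2,3,5,6,8,8a-hexahydroazulen-7(1H)-one, via methylideneoxolane 11 (not isolated)
Conditions: MeLi (10 mol %), phenetole, 200 °C (microwave, sealed vessel)
Reagents that add atoms: none
Why: The catalytic lithium alkoxide of 10 adds to the terminal alkyne and proton transfer from further 10 releases the 2-methylideneoxolane 11, whose allyl vinyl ether unit (C8=C7–O–C4–C3a=C8a) then undergoes a concerted, suprafacial [3,3] Claisen shift through a boat-like transition state, breaking O–C4 and forming C8–C8a. The closest known reaction type is the alkoxide-catalysed cycloisomerisation/Claisen ring expansion of 1-alkenylpent-4-yn-1-ols to cyclohept-4-enones. The temporary oxolane closes 5-exo-dig, and the seven-membered carbocycle closes by the sigmatropic shift itself, a two-carbon enlargement of the oxolane and not an exo or endo attack. The new quaternary centre C8a is controlled by the (S)-carbinol: only the rotamer that puts the oxolane CH2 on the C8a side can close a (Z)-cycloheptene, so the breaking C–O bond lies on one face of the cyclopentene and C8 is delivered to that same face, which is also the face opposite the OPMB group. The step needs the [3,3] shift to outrun migration of the exocyclic enol ether double bond into the ring and ionic [1,3] pathways; the catalytic amount of base, the unsubstituted alkyne terminus and the ring-constrained geometry should secure this, the tetrasubstituted C3a=C8a terminus costing only a higher temperature.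

**Step 7**
Reactants: 12 (3S,8aR)-3-(4-methoxybenzyloxy)-8a-methyl-2,3,5,6,8,8a-hexahydroazulen-7(1H)-one
Product: 13 (3S,8aR)-3-(4-methoxybenzyloxy)-8a-methyl-2,3,5,6,8,8a-hexahydroazulen-7(1H)-one ethylene ketal
Conditions: TMSOCH2CH2OTMS, TMSOTf (cat.), CH2Cl2, −78 to −20 °C; pyridine
Reagents that add atoms: 1,2-bis(trimethylsilyloxy)ethane, C[Si](C)(C)OCCO[Si](C)(C)C
Why: Ketalisation by silyl transfer under aprotic, cold conditions masks the C7 ketone against borane and the later organocerium reagent without moving the C3a=C4 double bond or cleaving the allylic PMB ether.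

**Step 8**
Reactants: 13 (3S,8aR)-3-(4-methoxybenzyloxy)-8a-methyl-2,3,5,6,8,8a-hexahydroazulen-7(1H)-one ethylene ketal
Product: 15 (3S,3aS,4S,8aR)-4-hydroxy-3-(4-methoxybenzyloxy)-8a-methyldecahydroazulen-7-one ethylene ketal, via alkylborane 14 (not isolated)
Conditions: BH3·THF, THF, 0 °C to rt; then NaOH, H2O2, 0 °C
Reagents that add atoms: hydrogen peroxide, OO
Why: Hydroboration–oxidation, in which BH3 should add syn across C3a=C4 with boron on the less substituted C4 and from the face opposite the angular methyl and the OPMB group, setting C4 and the trans ring fusion at C3a together, the C–B bond then being oxidised with retention.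

**Step 9**
Reactants: 15 (3S,3aS,4S,8aR)-4-hydroxy-3-(4-methoxybenzyloxy)-8a-methyldecahydroazulen-7-one ethylene ketal
Product: 16 (3S,3aR,4S,8aR)-4-(tert-butyldimethylsilyloxy)-3-(4-methoxybenzyloxy)-8a-methyldecahydroazulen-7-one ethylene ketal
Conditions: TBSOTf, 2,6-lutidine, CH2Cl2, 0 °C
Reagents that add atoms: tert-butyldimethylsilyl trifluoromethanesulfonate, CC(C)(C)[Si](C)(C)OS(=O)(=O)C(F)(F)F
Why: Silylation of the hindered secondary alcohol with the silyl triflate blocks O4 during the acylation of step 14, the descriptor at C3a changing only through the priority rules.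

**Step 10**
Reactants: 16 (3S,3aR,4S,8aR)-4-(tert-butyldimethylsilyloxy)-3-(4-methoxybenzyloxy)-8a-methyldecahydroazulen-7-one ethylene ketal
Product: 17 (3S,3aR,4S,8aR)-4-(tert-butyldimethylsilyloxy)-3-hydroxy-8a-methyldecahydroazulen-7-one ethylene ketal
Conditions: DDQ, CH2Cl2/aq. phosphate buffer (pH 7), 0 °C to rt
Reagents that add atoms: none
Why: Oxidative PMB cleavage (hydride abstraction from the electron-rich benzylic position, then hydrolysis of the oxocarbenium ion) leaves the silyl ether and the ketal in place.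

**Step 11**
Reactants: 17 (3S,3aR,4S,8aR)-4-(tert-butyldimethylsilyloxy)-3-hydroxy-8a-methyldecahydroazulen-7-one ethylene ketal
Product: 18 (3aS,4S,8aR)-4-(tert-butyldimethylsilyloxy)-8a-methyldecahydroazulene-3,7-dione 7-ethylene ketal
Conditions: Dess–Martin periodinane, pyridine, CH2Cl2, rt
Reagents that add atoms: none
Why: Dess–Martin oxidation under buffered, non-basic conditions should give the β-silyloxy ketone without epimerisation at C3a or β-elimination.

**Step 12**
Reactants: 19 4-hydroxybenzoic acid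
Product: 21 4-(tert-butyldimethylsilyloxy)benzoic acid, via bis-silyl derivative 20 (not isolated)
Conditions: TBSCl (2.2 equiv), imidazole, DMF, rt; then AcOH, THF/H2O, rt
Reagents that add atoms: tert-butyldimethylsilyl chloride, CC(C)(C)[Si](C)(C)Cl
Why: Silylation of both acidic OH groups followed by selective hydrolysis of the labile silyl ester leaves the phenol protected as its TBS ether.

**Step 13**
Reactants: 21 4-(tert-butyldimethylsilyloxy)benzoic acid
Product: 22 4-(tert-butyldimethylsilyloxy)benzoyl chloride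
Conditions: (COCl)2, DMF (cat.), CH2Cl2, 0 °C to rt
Reagents that add atoms: oxalyl chloride, O=C(Cl)C(Cl)=O
Why: Acid chloride formation through the Vilsmeier-type chloroiminium catalyst, conditions that aryl silyl ethers tolerate.

**Step 14**
Reactants: 18 (3aS,4S,8aR)-4-(tert-butyldimethylsilyloxy)-8a-methyldecahydroazulene-3,7-dione 7-ethylene ketal; 22 4-(tert-butyldimethylsilyloxy)benzoyl chloride
Product: 24 (3R,3aS,4S,8aR)-4-(tert-butyldimethylsilyloxy)-8a-methyl-7-oxo-3-(propan-2-yl)decahydroazulen-3-yl 4-(tert-butyldimethylsilyloxy)benzoate 7-ethylene ketal, via cerium alkoxide 23 (not isolated)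
Conditions: i-PrLi, CeCl3, THF, −78 °C; then 22, −78 °C to rt
Reagents that add atoms: isopropyllithium, [Li]C(C)C
Why: Organocerium 1,2-addition (weakly basic, so the enolisable β-silyloxy ketone should not be deprotonated) from the face of the cyclopentanone opposite the C3a substituent and the angular methyl sets C3, and the congested alkoxide is O-acylated in the same flask, which avoids a separate esterification of a tertiary alcohol.

**Step 15**
Reactants: 24 (3R,3aS,4S,8aR)-4-(tert-butyldimethylsilyloxy)-8a-methyl-7-oxo-3-(propan-2-yl)decahydroazulen-3-yl 4-(tert-butyldimethylsilyloxy)benzoate 7-ethylene ketal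
Product: 25 (3R,3aS,4S,8aR)-4-(tert-butyldimethylsilyloxy)-8a-methyl-7-oxo-3-(propan-2-yl)decahydroazulen-3-yl 4-(tert-butyldimethylsilyloxy)benzoate
Conditions: PPTS, acetone/H2O, 55 °C
Reagents that add atoms: water, O
Why: Mild acid-catalysed ketal hydrolysis frees the C7 ketone while the hindered secondary and the aryl silyl ethers and the tertiary ester should survive the pyridinium acid.

**Step 16**
Reactants: 25 (3R,3aS,4S,8aR)-4-(tert-butyldimethylsilyloxy)-8a-methyl-7-oxo-3-(propan-2-yl)decahydroazulen-3-yl 4-(tert-butyldimethylsilyloxy)benzoate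
Product: 27 (3R,3aS,4S,8aR)-4-(tert-butyldimethylsilyloxy)-6,8a-dimethyl-7-oxo-3-(propan-2-yl)decahydroazulen-3-yl 4-(tert-butyldimethylsilyloxy)benzoate (both C6 epimers), via lithium enolate 26 (not isolated)
Conditions: LiN(i-Pr)2, THF, −78 °C; MeI, −78 to −20 °C
Reagents that add atoms: iodomethane, CI
Why: Kinetic enolate alkylation, in which the amide base should remove a C6 proton and not a C8 proton next to the quaternary C8a, the two C6 epimers converging in step 17.

**Step 17**
Reactants: 27 (3R,3aS,4S,8aR)-4-(tert-butyldimethylsilyloxy)-6,8a-dimethyl-7-oxo-3-(propan-2-yl)decahydroazulen-3-yl 4-(tert-butyldimethylsilyloxy)benzoate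
Product: 28 (3R,3aS,4S,8aR)-4-(tert-butyldimethylsilyloxy)-6,8a-dimethyl-7-oxo-3-(propan-2-yl)-1,2,3,3a,4,7,8,8a-octahydroazulen-3-yl 4-(tert-butyldimethylsilyloxy)benzoate
Conditions: IBX, DMSO/fluorobenzene, 70 °C
Reagents that add atoms: none
Why: IBX dehydrogenation of the ketone through its more substituted enol, where only the C5–C6 side can be desaturated because C8a carries no hydrogen, should give the endocyclic trisubstituted enone.

**Step 18**
Reactants: 28 (3R,3aS,4S,8aR)-4-(tert-butyldimethylsilyloxy)-6,8a-dimethyl-7-oxo-3-(propan-2-yl)-1,2,3,3a,4,7,8,8a-octahydroazulen-3-yl 4-(tert-butyldimethylsilyloxy)benzoate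
Product: 29 (3R,3aS,4S,8aR)-4-hydroxy-6,8a-dimethyl-7-oxo-3-(propan-2-yl)-1,2,3,3a,4,7,8,8a-octahydroazulen-3-yl 4-hydroxybenzoate
Conditions: HF·pyridine, THF, 0 °C to rt
Reagents that add atoms: none
Why: Desilylation with a weakly acidic fluoride source removes the alkyl and the aryl silyl ether in one operation without the base that could move the acyl group from the tertiary to the neighbouring secondary oxygen.

**Compound list**
1 | 2-bromo-3-methylcyclopent-2-en-1-one | CC1=C(Br)C(=O)CC1 | starting material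
2 | (S)-2-bromo-3-methylcyclopent-2-en-1-ol | CC1=C(Br)[C@@H](O)CC1 | intermediate
3 | (S)-2-bromo-3-methylcyclopent-2-en-1-yl 4-methoxybenzyl ether | CC1=C(Br)[C@@H](OCc2ccc(OC)cc2)CC1 | intermediate
4 | 5-(trimethylsilyl)pent-4-ynoic acid | C[Si](C)(C)C#CCCC(=O)O | starting material
5 | N-methoxy-N-methyl-5-(trimethylsilyl)pent-4-ynamide | CON(C)C(=O)CCC#C[Si](C)(C)C | intermediate
6 | [(5S)-5-(4-methoxybenzyloxy)-2-methylcyclopent-1-en-1-yl]lithium | CC1=C([Li])[C@@H](OCc2ccc(OC)cc2)CC1 | intermediate (not isolated)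
7 | lithium alkoxide of the N-methoxy-N-methyl hemiaminal from 6 and 5 (tetrahedral adduct) | CC1=C(C(O[Li])(CCC#C[Si](C)(C)C)N(C)OC)[C@@H](OCc2ccc(OC)cc2)CC1 | intermediate (not isolated)
8 | 1-[(5S)-5-(4-methoxybenzyloxy)-2-methylcyclopent-1-en-1-yl]-5-(trimethylsilyl)pent-4-yn-1-one | CC1=C(C(=O)CCC#C[Si](C)(C)C)[C@@H](OCc2ccc(OC)cc2)CC1 | intermediate
9 | (1S)-1-[(5S)-5-(4-methoxybenzyloxy)-2-methylcyclopent-1-en-1-yl]-5-(trimethylsilyl)pent-4-yn-1-ol | CC1=C([C@@H](O)CCC#C[Si](C)(C)C)[C@@H](OCc2ccc(OC)cc2)CC1 | intermediate (not isolated)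
10 | (1S)-1-[(5S)-5-(4-methoxybenzyloxy)-2-methylcyclopent-1-en-1-yl]pent-4-yn-1-ol | CC1=C([C@@H](O)CCC#C)[C@@H](OCc2ccc(OC)cc2)CC1 | intermediate
11 | (2S)-2-[(5S)-5-(4-methoxybenzyloxy)-2-methylcyclopent-1-en-1-yl]-5-methylideneoxolane | C=C1CC[C@@H](C2=C(C)CC[C@@H]2OCc2ccc(OC)cc2)O1 | intermediate (not isolated)
12 | (3S,8aR)-3-(4-methoxybenzyloxy)-8a-methyl-2,3,5,6,8,8a-hexahydroazulen-7(1H)-one | C1CC=C2[C@](C)(CC[C@@H]2OCc2ccc(OC)cc2)CC1=O | intermediate
13 | ethylene ketal of 12 at C7, (3S,8aR) | C1CC=C2[C@](C)(CC[C@@H]2OCc2ccc(OC)cc2)CC13OCCO3 | intermediate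
14 | C4 monoalkylborane from syn addition of BH3 to 13 (boron at C4, hydrogen at C3a, both anti to the angular methyl) | C1C[C@H](B)[C@@H]2[C@](C)(CC[C@@H]2OCc2ccc(OC)cc2)CC13OCCO3 | intermediate (not isolated)
15 | (3S,3aS,4S,8aR)-4-hydroxy-3-(4-methoxybenzyloxy)-8a-methyldecahydroazulen-7-one ethylene ketal | C1C[C@H](O)[C@@H]2[C@](C)(CC[C@@H]2OCc2ccc(OC)cc2)CC13OCCO3 | intermediate
16 | (3S,3aR,4S,8aR)-4-(tert-butyldimethylsilyloxy)-3-(4-methoxybenzyloxy)-8a-methyldecahydroazulen-7-one ethylene ketal | C1C[C@H](O[Si](C)(C)C(C)(C)C)[C@@H]2[C@](C)(CC[C@@H]2OCc2ccc(OC)cc2)CC13OCCO3 | intermediate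
17 | (3S,3aR,4S,8aR)-4-(tert-butyldimethylsilyloxy)-3-hydroxy-8a-methyldecahydroazulen-7-one ethylene ketal | C1C[C@H](O[Si](C)(C)C(C)(C)C)[C@@H]2[C@](C)(CC[C@@H]2O)CC13OCCO3 | intermediate
18 | (3aS,4S,8aR)-4-(tert-butyldimethylsilyloxy)-8a-methyldecahydroazulene-3,7-dione 7-ethylene ketal | C1C[C@H](O[Si](C)(C)C(C)(C)C)[C@@H]2[C@](C)(CCC2=O)CC13OCCO3 | intermediate
19 | 4-hydroxybenzoic acid | OC(=O)c1ccc(O)cc1 | starting material
20 | tert-butyldimethylsilyl 4-(tert-butyldimethylsilyloxy)benzoate | CC(C)(C)[Si](C)(C)OC(=O)c1ccc(O[Si](C)(C)C(C)(C)C)cc1 | intermediate (not isolated)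
21 | 4-(tert-butyldimethylsilyloxy)benzoic acid | OC(=O)c1ccc(O[Si](C)(C)C(C)(C)C)cc1 | intermediate
22 | 4-(tert-butyldimethylsilyloxy)benzoyl chloride | ClC(=O)c1ccc(O[Si](C)(C)C(C)(C)C)cc1 | intermediate
23 | dichlorocerium (3R,3aS,4S,8aR)-alkoxide from isopropyl addition to 18 (isopropyl cis to H-3a) | C1C[C@H](O[Si](C)(C)C(C)(C)C)[C@@H]2[C@](C)(CC[C@@]2(O[Ce](Cl)Cl)C(C)C)CC13OCCO3 | intermediate (not isolated)
24 | (3R,3aS,4S,8aR)-4-(tert-butyldimethylsilyloxy)-8a-methyl-7-oxo-3-(propan-2-yl)decahydroazulen-3-yl 4-(tert-butyldimethylsilyloxy)benzoate 7-ethylene ketal | C1C[C@H](O[Si](C)(C)C(C)(C)C)[C@@H]2[C@](C)(CC[C@@]2(OC(=O)c2ccc(O[Si](C)(C)C(C)(C)C)cc2)C(C)C)CC13OCCO3 | intermediate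
25 | (3R,3aS,4S,8aR)-4-(tert-butyldimethylsilyloxy)-8a-methyl-7-oxo-3-(propan-2-yl)decahydroazulen-3-yl 4-(tert-butyldimethylsilyloxy)benzoate | C1C[C@H](O[Si](C)(C)C(C)(C)C)[C@@H]2[C@](C)(CC[C@@]2(OC(=O)c2ccc(O[Si](C)(C)C(C)(C)C)cc2)C(C)C)CC1=O | intermediate
26 | lithium C6=C7 enolate of 25 | [Li]OC1=CC[C@H](O[Si](C)(C)C(C)(C)C)[C@@H]2[C@](C)(CC[C@@]2(OC(=O)c2ccc(O[Si](C)(C)C(C)(C)C)cc2)C(C)C)C1 | intermediate (not isolated)
27 | (3R,3aS,4S,8aR)-4-(tert-butyldimethylsilyloxy)-6,8a-dimethyl-7-oxo-3-(propan-2-yl)decahydroazulen-3-yl 4-(tert-butyldimethylsilyloxy)benzoate, both C6 epimers | CC1C[C@H](O[Si](C)(C)C(C)(C)C)[C@@H]2[C@](C)(CC[C@@]2(OC(=O)c2ccc(O[Si](C)(C)C(C)(C)C)cc2)C(C)C)CC1=O | intermediate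
28 | (3R,3aS,4S,8aR)-4-(tert-butyldimethylsilyloxy)-6,8a-dimethyl-7-oxo-3-(propan-2-yl)-1,2,3,3a,4,7,8,8a-octahydroazulen-3-yl 4-(tert-butyldimethylsilyloxy)benzoate | CC1=C[C@H](O[Si](C)(C)C(C)(C)C)[C@@H]2[C@](C)(CC[C@@]2(OC(=O)c2ccc(O[Si](C)(C)C(C)(C)C)cc2)C(C)C)CC1=O | intermediate
29 | (3R,3aS,4S,8aR)-4-hydroxy-6,8a-dimethyl-7-oxo-3-(propan-2-yl)-1,2,3,3a,4,7,8,8a-octahydroazulen-3-yl 4-hydroxybenzoate | CC1=C[C@H](O)[C@@H]2[C@](C)(CC[C@@]2(OC(=O)c2ccc(O)cc2)C(C)C)CC1=O | target

**Totals**
Total step count: 18.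
Longest linear sequence: 15 steps (steps 1, 2, 4 to 11 and 14 to 18); steps 3, 12 and 13 make the two side fragments.

**Steps most likely to fail**

Step 6. The [3,3] shift may be slow at the tetrasubstituted alkene terminus (the ring methyl must turn inward in the boat transition state). During that time the base could move the exocyclic enol ether double bond into the oxolane ring, or the allylic C–O bond could ionise with loss of chirality transfer. Fallback, from 10 back to 12: 10 is cycloisomerised under neutral conditions (Ph3PAuNTf2 cat., CH2Cl2, rt) and the methylideneoxolane 11 is isolated. Treatment with i-Bu3Al (CH2Cl2, −78 °C to rt) then promotes the Claisen ring enlargement at low temperature as a Lewis-acid-triggered process, the aluminium reagent reducing the new ketone in the same flask by β-hydride transfer. This should give (3S,8aR)-3-(4-methoxybenzyloxy)-8a-methyl-1,2,3,5,6,7,8,8a-octahydroazulen-7-ol F1 (C7 epimers), and Dess–Martin oxidation of F1 returns 12.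

Step 14. The hindered ketone may be enolised with loss of the β-silyloxy group, reduced by hydride transfer from the branched nucleophile, or the congested alkoxide may be acylated incompletely. Fallback, from 18 back to 24: 2-propenylmagnesium bromide with CeCl3 (a smaller nucleophile with no transferable β-hydrogen) should add from the same face to give the tertiary allylic alcohol (3S,3aS,4S,8aR)-4-(tert-butyldimethylsilyloxy)-3-hydroxy-8a-methyl-3-(prop-1-en-2-yl)decahydroazulen-7-one ethylene ketal F2. Hydrogenation (H2, PtO2, EtOAc) saturates the isopropenyl group to the isopropyl carbinol (3R,3aS,4S,8aR)-4-(tert-butyldimethylsilyloxy)-3-hydroxy-8a-methyl-3-(propan-2-yl)decahydroazulen-7-one ethylene ketal F3. Its potassium alkoxide (KN(SiMe3)2, THF, −78 °C) is then acylated with 22 to give 24.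

Step 8. Hydroboration of an alkene flanked by two fully substituted carbons may be slow, and the facial discrimination by the angular methyl may be insufficient. Fallback, from 13 back to 18: DDQ removes the PMB group to give the allylic alcohol (3S,8aR)-3-hydroxy-8a-methyl-2,3,5,6,8,8a-hexahydroazulen-7(1H)-one ethylene ketal F4. Dess–Martin oxidation gives the enone (8aR)-8a-methyl-1,2,5,6,8,8a-hexahydroazulene-3,7-dione 7-ethylene ketal F5, in which C4 is the β-carbon. Copper-catalysed conjugate borylation (CuCl, NaOt-Bu, Xantphos, B2pin2, MeOH, THF) should place boron at C4 anti to the angular methyl and protonate the enolate at C3a, giving the C4 pinacol boronate of the saturated C3 ketone F6. Oxidation with NaBO3 gives (3aS,4S,8aR)-4-hydroxy-8a-methyldecahydroazulene-3,7-dione 7-ethylene ketal F7, in which C3a can still be corrected by mild base equilibration. Silylation (TBSOTf, 2,6-lutidine) then gives 18.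

**Further compounds**
F1 | step 6 | (3S,8aR)-3-(4-methoxybenzyloxy)-8a-methyl-1,2,3,5,6,7,8,8a-octahydroazulen-7-ol (C7 epimers) | C1CC=C2[C@](C)(CC[C@@H]2OCc2ccc(OC)cc2)CC1O
F2 | step 14 | (3S,3aS,4S,8aR)-4-(tert-butyldimethylsilyloxy)-3-hydroxy-8a-methyl-3-(prop-1-en-2-yl)decahydroazulen-7-one ethylene ketal | C1C[C@H](O[Si](C)(C)C(C)(C)C)[C@@H]2[C@](C)(CC[C@@]2(O)C(C)=C)CC13OCCO3
F3 | step 14 | (3R,3aS,4S,8aR)-4-(tert-butyldimethylsilyloxy)-3-hydroxy-8a-methyl-3-(propan-2-yl)decahydroazulen-7-one ethylene ketal | C1C[C@H](O[Si](C)(C)C(C)(C)C)[C@@H]2[C@](C)(CC[C@@]2(O)C(C)C)CC13OCCO3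
F4 | step 8 | (3S,8aR)-3-hydroxy-8a-methyl-2,3,5,6,8,8a-hexahydroazulen-7(1H)-one ethylene ketal | C1CC=C2[C@](C)(CC[C@@H]2O)CC13OCCO3
F5 | step 8 | (8aR)-8a-methyl-1,2,5,6,8,8a-hexahydroazulene-3,7-dione 7-ethylene ketal | C1CC=C2[C@](C)(CCC2=O)CC13OCCO3
F6 | step 8 | C4 pinacol boronate corresponding to F7 (boron in place of the C4 hydroxyl, same configuration) | C1C[C@H](B3OC(C)(C)C(C)(C)O3)[C@@H]2[C@](C)(CCC2=O)CC14OCCO4
F7 | step 8 | (3aS,4S,8aR)-4-hydroxy-8a-methyldecahydroazulene-3,7-dione 7-ethylene ketal | C1C[C@H](O)[C@@H]2[C@](C)(CCC2=O)CC13OCCO3
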